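**Strategy.** The six-membered ring (C1 CHOAc, C2 CH2, C3 CHBr, C4 CMe2, C5=C6; side chain C7, C8) is cut at C1–C2 and C3–C4. The key step exploits the position of C3 between the quaternary C4 and the C2 methylene: a vinyl group on boron supplies C2–C3, takes C4 from boron by a 1,2-metallate shift and receives the C1 carbonyl from palladium, so the open C1–C5 chain and the C3–B stereocentre arise together. Its precursor is the ate complex of α,α-dimethylallyl pinacol boronate and vinyllithium, coupled with morpholine-4-carbonyl chloride. Metathesis then closes the ring at C5=C6, and the boron is later exchanged for bromine with inversion.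

Key step: step 3

Assumption: the MandyPhos enantiomer used is the one that gives the 3R boronic ester 9; if the sense of induction with a tertiary allylic migrating group is the reverse, the antipodal ligand is taken. Both CBS reductions are assigned by the usual model, with the alkenyl group as the large substituent. The labels C1–C8 below are those of the target as defined above.

Remark on the precursor: the pinacol ester is kept because its bulk slows 1,3-borotropic shift of the tertiary allyl boronate and because it is the ester needed for the later bromination. Vinyllithium made from vinyl bromide carries LiBr, so NaOTf is added in the coupling to exchange halide for triflate.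

**Step 1**
Reactants: 1 1-chloro-3-methylbut-2-ene (prenyl chloride); 2 2-isopropoxy-4,4,5,5-tetramethyl-1,3,2-dioxaborolane
Product: 4 4,4,5,5-tetramethyl-2-(2-methylbut-3-en-2-yl)-1,3,2-dioxaborolane, via prenylmagnesium chloride 3 (not isolated)
Conditions: Mg, THF, 0 °C; then 2, THF, −78 °C to rt; aq. NH4Cl
Reagents that add atoms: none
Why: An allylic Grignard reagent attacks the alkoxy boronate through its γ-carbon (SE2′ borylation of an allylmagnesium reagent), which places boron on the tertiary carbon, and the pinacol ester is slow to rearrange to the prenyl isomer.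

**Step 2**
Reactants: 5 vinyl bromide
Product: 6 vinyllithium (solution, used at once)
Conditions: t-BuLi (2 equiv), Et2O, −78 °C
Reagents that add atoms: tert-butyllithium, [Li]C(C)(C)C
Why: Bromine–lithium exchange at low temperature is fast for vinyl bromide, and the second equivalent of t-BuLi removes the t-BuBr formed.

**Step 3**
Reactants: 4 4,4,5,5-tetramethyl-2-(2-methylbut-3-en-2-yl)-1,3,2-dioxaborolane; 6 vinyllithium; 7 morpholine-4-carbonyl chloride
Product: 9 (3R)-4,4-dimethyl-1-(morpholin-4-yl)-3-(4,4,5,5-tetramethyl-1,3,2-dioxaborolan-2-yl)hex-5-en-1-one, via lithium vinyl boronate complex 8 (not isolated)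
Conditions: 4 + 6, THF/Et2O, −78 to 0 °C; then Pd(OAc)2 (2 mol%), 1,1′-bis[bis(4-methoxy-3,5-dimethylphenyl)phosphino]-2,2′-bis[α-(dimethylamino)benzyl]ferrocene (MandyPhos, one enantiomer, 2.4 mol%), NaOTf, 7, THF, 40 °C
Reagents that add atoms: none
Why: Proposed new method: zerovalent palladium adds oxidatively to carbamoyl chloride 7, the carbamoyl complex of divalent palladium (kept cationic by NaOTf) binds the B-vinyl group of 8, the tertiary allyl carbon C4 shifts from boron to C3 on the face opposite palladium, and reductive elimination joins C2 to the C1 carbonyl. The closest known reaction type is the palladium-catalysed enantioselective conjunctive cross-coupling of vinylboron ate complexes with carbamoyl chlorides to β-boryl amides, known for aryl, primary and secondary alkyl migrating groups but not for a tertiary allylic one. No ring is closed: the step forms C3–C4 and C1–C2 and so the open C1–C5 chain. The single new stereocentre, C3, is set by the chiral ferrocenyl diphosphine on palladium, which selects the face of the vinyl group that is bound while C4 arrives anti. The step needs the 1,2-shift to outrun transfer of the allyl group to palladium (directly or by γ-attack) and plain vinyl transfer; the electron-rich, fully substituted migrating carbon, the bulk of the pinacol ester around boron and the cationic, alkene-seeking palladium centre should favour migration.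

**Step 4**
Reactants: 9 (3R)-4,4-dimethyl-1-(morpholin-4-yl)-3-(4,4,5,5-tetramethyl-1,3,2-dioxaborolan-2-yl)hex-5-en-1-one; 10 vinylmagnesium bromide
Product: 11 (5R)-6,6-dimethyl-5-(4,4,5,5-tetramethyl-1,3,2-dioxaborolan-2-yl)octa-1,7-dien-3-one
Conditions: THF, −20 to 0 °C; inverse quench into cold 1 M HCl
Reagents that add atoms: none
Why: A morpholine amide behaves like a Weinreb amide, so the magnesium hemiaminal persists until the acidic quench and the vinyl ketone forms without over-addition, while the hindered secondary boronic ester is left alone and the acid keeps freed morpholine from adding to the enone.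

**Step 5**
Reactants: 11 (5R)-6,6-dimethyl-5-(4,4,5,5-tetramethyl-1,3,2-dioxaborolan-2-yl)octa-1,7-dien-3-one
Product: 12 (5R)-4,4-dimethyl-5-(4,4,5,5-tetramethyl-1,3,2-dioxaborolan-2-yl)cyclohex-2-en-1-one
Conditions: second-generation Grubbs catalyst (5 mol%), CH2Cl2 (0.01 M), 40 °C
Reagents that add atoms: none
Why: Ring-closing metathesis of the vinyl ketone onto the terminal alkene forms the six-membered enone with loss of ethene, helped by the gem-dimethyl group, and the ruthenium carbene tolerates the boronic ester.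

**Step 6**
Reactants: 12 (5R)-4,4-dimethyl-5-(4,4,5,5-tetramethyl-1,3,2-dioxaborolan-2-yl)cyclohex-2-en-1-one
Product: 13 (5R)-2-iodo-4,4-dimethyl-5-(4,4,5,5-tetramethyl-1,3,2-dioxaborolan-2-yl)cyclohex-2-en-1-one
Conditions: I2, pyridine, CH2Cl2, 0 °C to rt
Reagents that add atoms: iodine, II
Why: α-Iodination of an enone by pyridine addition, iodination and elimination is established for 4,4-dimethylcyclohex-2-enone and does not touch an alkyl boronic ester.

**Step 7**
Reactants: 13 (5R)-2-iodo-4,4-dimethyl-5-(4,4,5,5-tetramethyl-1,3,2-dioxaborolan-2-yl)cyclohex-2-en-1-one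
Product: 14 (1R,5R)-2-iodo-4,4-dimethyl-5-(4,4,5,5-tetramethyl-1,3,2-dioxaborolan-2-yl)cyclohex-2-en-1-ol
Conditions: (S)-1-methyl-3,3-diphenyltetrahydro-1H,3H-pyrrolo[1,2-c][1,3,2]oxazaborole (20 mol%), BH3·SMe2, THF, −20 °C; MeOH
Reagents that add atoms: none
Why: Corey–Bakshi–Shibata reduction, for which 2-iodoenones are very good substrates (α-iodovinyl as the large group), should set C1 as R under catalyst control, placing the hydroxyl trans to boron against the modest substrate preference for the cis alcohol.

**Step 8**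
Reactants: 14 (1R,5R)-2-iodo-4,4-dimethyl-5-(4,4,5,5-tetramethyl-1,3,2-dioxaborolan-2-yl)cyclohex-2-en-1-ol
Product: 15 tert-butyl{[(1R,5R)-2-iodo-4,4-dimethyl-5-(4,4,5,5-tetramethyl-1,3,2-dioxaborolan-2-yl)cyclohex-2-en-1-yl]oxy}dimethylsilane
Conditions: TBSCl, imidazole, DMF, rt
Reagents that add atoms: tert-butyldimethylsilyl chloride, CC(C)(C)[Si](C)(C)Cl
Why: Standard silylation of a secondary allylic alcohol gives an ether that withstands the aryllithium, Grignard, borane and Appel steps that follow.

**Step 9**
Reactants: 15 tert-butyl{[(1R,5R)-2-iodo-4,4-dimethyl-5-(4,4,5,5-tetramethyl-1,3,2-dioxaborolan-2-yl)cyclohex-2-en-1-yl]oxy}dimethylsilane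
Product: 17 tert-butyl{[(1R,5S)-5-bromo-2-iodo-4,4-dimethylcyclohex-2-en-1-yl]oxy}dimethylsilane, via lithium aryl boronate complex 16 (not isolated)
Conditions: 1-bromo-3,5-bis(trifluoromethyl)phenyl bromide-derived aryllithium (from 1-bromo-3,5-bis(trifluoromethyl)benzene, n-BuLi, THF, −78 °C); then 15; then NBS, THF, −78 °C to rt
Reagents that add atoms: N-bromosuccinimide, O=C1CCC(=O)N1Br
Why: The electron-poor aryllithium adds to boron to give a nucleophilic boronate complex that NBS attacks at carbon from the side opposite boron (SE2 with inversion, the stereospecific halogenation of secondary boronic ester ate complexes), so the 3R C–B bond should become the 3S C–Br bond, and the stabilised aryllithium should not exchange with the alkenyl iodide.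

**Step 10**
Reactants: 17 tert-butyl{[(1R,5S)-5-bromo-2-iodo-4,4-dimethylcyclohex-2-en-1-yl]oxy}dimethylsilane; 18 2-chloro-N-methoxy-N-methylacetamide
Product: 20 1-[(4S,6R)-4-bromo-6-{[tert-butyl(dimethyl)silyl]oxy}-3,3-dimethylcyclohex-1-en-1-yl]-2-chloroethan-1-one, via alkenylmagnesium chloride 19 (not isolated)
Conditions: i-PrMgCl·LiCl, THF, −20 to 0 °C; then 18, −20 °C to rt; aq. NH4Cl
Reagents that add atoms: none
Why: Iodine–magnesium exchange of the alkenyl iodide spares the secondary alkyl bromide and the silyl ether, and the alkenylmagnesium adds once to the Weinreb amide (Weinreb ketone synthesis) to give the chloromethyl ketone.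

**Step 11**
Reactants: 20 1-[(4S,6R)-4-bromo-6-{[tert-butyl(dimethyl)silyl]oxy}-3,3-dimethylcyclohex-1-en-1-yl]-2-chloroethan-1-one
Product: 21 (1S)-1-[(4S,6R)-4-bromo-6-{[tert-butyl(dimethyl)silyl]oxy}-3,3-dimethylcyclohex-1-en-1-yl]-2-chloroethan-1-ol
Conditions: (S)-1-methyl-3,3-diphenyltetrahydro-1H,3H-pyrrolo[1,2-c][1,3,2]oxazaborole (20 mol%), BH3·SMe2, THF, −30 °C; MeOH
Reagents that add atoms: none
Why: Corey–Bakshi–Shibata reduction of α-chloro ketones is reliable, and with the fully substituted cyclohexenyl group as the large substituent and CH2Cl as the small one the (S)-catalyst should give the 7S chlorohydrin under catalyst control.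

**Step 12**
Reactants: 21 (1S)-1-[(4S,6R)-4-bromo-6-{[tert-butyl(dimethyl)silyl]oxy}-3,3-dimethylcyclohex-1-en-1-yl]-2-chloroethan-1-ol
Product: 22 {[(1R,5S)-5-bromo-2-[(1R)-1-bromo-2-chloroethyl]-4,4-dimethylcyclohex-2-en-1-yl]oxy}(tert-butyl)dimethylsilane
Conditions: CBr4, PPh3, CH2Cl2, 0 °C
Reagents that add atoms: carbon tetrabromide, BrC(Br)(Br)Br
Why: In the Appel reaction bromide displaces the alkoxyphosphonium group by SN2, turning the 7S alcohol into the 7R bromide with inversion, while the electron-withdrawing CH2Cl group disfavours ionisation and the quaternary C4 shields C5 from SN2′ attack.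

**Step 13**
Reactants: 22 {[(1R,5S)-5-bromo-2-[(1R)-1-bromo-2-chloroethyl]-4,4-dimethylcyclohex-2-en-1-yl]oxy}(tert-butyl)dimethylsilane
Product: 23 (1R,5S)-5-bromo-2-[(1R)-1-bromo-2-chloroethyl]-4,4-dimethylcyclohex-2-en-1-ol
Conditions: HF·pyridine, pyridine, THF, 0 °C to rt
Reagents that add atoms: none
Why: Buffered HF cleaves the silyl ether under conditions mild enough to spare the allylic bromide, the neopentylic bromide and the chloride.

**Step 14**
Reactants: 23 (1R,5S)-5-bromo-2-[(1R)-1-bromo-2-chloroethyl]-4,4-dimethylcyclohex-2-en-1-ol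
Product: 24 (1R,5S)-5-bromo-2-[(1R)-1-bromo-2-chloroethyl]-4,4-dimethylcyclohex-2-en-1-yl acetate
Conditions: Ac2O, pyridine, DMAP (cat.), CH2Cl2, 0 °C
Reagents that add atoms: acetic anhydride, CC(=O)OC(C)=O
Why: Acylation under nucleophilic catalysis occurs at oxygen with retention, giving the 1R acetate cis to the ring bromine as in the target.

**Compound list**
1 | 1-chloro-3-methylbut-2-ene | CC(C)=CCCl | starting material
2 | 2-isopropoxy-4,4,5,5-tetramethyl-1,3,2-dioxaborolane | CC(C)OB1OC(C)(C)C(C)(C)O1 | starting material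
3 | prenylmagnesium chloride | CC(C)=CC[Mg]Cl | intermediate
4 | 4,4,5,5-tetramethyl-2-(2-methylbut-3-en-2-yl)-1,3,2-dioxaborolane | C=CC(C)(C)B1OC(C)(C)C(C)(C)O1 | intermediate
5 | vinyl bromide | C=CBr | starting material
6 | vinyllithium | [Li]C=C | intermediate
7 | morpholine-4-carbonyl chloride | O=C(Cl)N1CCOCC1 | starting material
8 | lithium (2-methylbut-3-en-2-yl)(vinyl)(pinacolato)borate | [Li+].C=C[B-]1(OC(C)(C)C(C)(C)O1)C(C)(C)C=C | intermediate
9 | (3R)-4,4-dimethyl-1-(morpholin-4-yl)-3-(4,4,5,5-tetramethyl-1,3,2-dioxaborolan-2-yl)hex-5-en-1-one | O=C(C[C@@H](B1OC(C)(C)C(C)(C)O1)C(C)(C)C=C)N1CCOCC1 | intermediate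
10 | vinylmagnesium bromide | C=C[Mg]Br | starting material
11 | (5R)-6,6-dimethyl-5-(4,4,5,5-tetramethyl-1,3,2-dioxaborolan-2-yl)octa-1,7-dien-3-one | C=CC(=O)C[C@@H](B1OC(C)(C)C(C)(C)O1)C(C)(C)C=C | intermediate
12 | (5R)-4,4-dimethyl-5-(4,4,5,5-tetramethyl-1,3,2-dioxaborolan-2-yl)cyclohex-2-en-1-one | O=C1C[C@@H](B2OC(C)(C)C(C)(C)O2)C(C)(C)C=C1 | intermediate
13 | (5R)-2-iodo-4,4-dimethyl-5-(4,4,5,5-tetramethyl-1,3,2-dioxaborolan-2-yl)cyclohex-2-en-1-one | O=C1C[C@@H](B2OC(C)(C)C(C)(C)O2)C(C)(C)C=C1I | intermediate
14 | (1R,5R)-2-iodo-4,4-dimethyl-5-(4,4,5,5-tetramethyl-1,3,2-dioxaborolan-2-yl)cyclohex-2-en-1-ol | O[C@@H]1C[C@@H](B2OC(C)(C)C(C)(C)O2)C(C)(C)C=C1I | intermediate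
15 | tert-butyl{[(1R,5R)-2-iodo-4,4-dimethyl-5-(4,4,5,5-tetramethyl-1,3,2-dioxaborolan-2-yl)cyclohex-2-en-1-yl]oxy}dimethylsilane | CC(C)(C)[Si](C)(C)O[C@@H]1C[C@@H](B2OC(C)(C)C(C)(C)O2)C(C)(C)C=C1I | intermediate
16 | lithium [3,5-bis(trifluoromethyl)phenyl][(1R,5R)-5-{[tert-butyl(dimethyl)silyl]oxy}-4-iodo-2,2-dimethylcyclohex-3-en-1-yl](pinacolato)borate | [Li+].CC(C)(C)[Si](C)(C)O[C@@H]1C[C@@H]([B-]2(OC(C)(C)C(C)(C)O2)c3cc(cc(c3)C(F)(F)F)C(F)(F)F)C(C)(C)C=C1I | intermediate
17 | tert-butyl{[(1R,5S)-5-bromo-2-iodo-4,4-dimethylcyclohex-2-en-1-yl]oxy}dimethylsilane | CC(C)(C)[Si](C)(C)O[C@@H]1C[C@H](Br)C(C)(C)C=C1I | intermediate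
18 | 2-chloro-N-methoxy-N-methylacetamide | CON(C)C(=O)CCl | starting material
19 | [(4S,6R)-4-bromo-6-{[tert-butyl(dimethyl)silyl]oxy}-3,3-dimethylcyclohex-1-en-1-yl]magnesium chloride | CC(C)(C)[Si](C)(C)O[C@@H]1C[C@H](Br)C(C)(C)C=C1[Mg]Cl | intermediate
20 | 1-[(4S,6R)-4-bromo-6-{[tert-butyl(dimethyl)silyl]oxy}-3,3-dimethylcyclohex-1-en-1-yl]-2-chloroethan-1-one | CC(C)(C)[Si](C)(C)O[C@@H]1C[C@H](Br)C(C)(C)C=C1C(=O)CCl | intermediate
21 | (1S)-1-[(4S,6R)-4-bromo-6-{[tert-butyl(dimethyl)silyl]oxy}-3,3-dimethylcyclohex-1-en-1-yl]-2-chloroethan-1-ol | CC(C)(C)[Si](C)(C)O[C@@H]1C[C@H](Br)C(C)(C)C=C1[C@H](O)CCl | intermediate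
22 | {[(1R,5S)-5-bromo-2-[(1R)-1-bromo-2-chloroethyl]-4,4-dimethylcyclohex-2-en-1-yl]oxy}(tert-butyl)dimethylsilane | CC(C)(C)[Si](C)(C)O[C@@H]1C[C@H](Br)C(C)(C)C=C1[C@@H](Br)CCl | intermediate
23 | (1R,5S)-5-bromo-2-[(1R)-1-bromo-2-chloroethyl]-4,4-dimethylcyclohex-2-en-1-ol | O[C@@H]1C[C@H](Br)C(C)(C)C=C1[C@@H](Br)CCl | intermediate
24 | (1R,5S)-5-bromo-2-[(1R)-1-bromo-2-chloroethyl]-4,4-dimethylcyclohex-2-en-1-yl acetate | CC(=O)O[C@@H]1C[C@H](Br)C(C)(C)C=C1[C@@H](Br)CCl | target

**Step count.** Total: 14 steps. Longest linear sequence: 13 steps (step 1, then steps 3–14); step 2 is a one-step side branch.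

**Steps most likely to fail**

Step 3 (Proposed new method). The hindered tertiary allyl group may migrate too slowly, so that the allyl group passes from boron to palladium, the allylboronate reacts through its γ-carbon, or the vinyl group is simply transferred; the enantioselectivity with this migrating group is also untested. The fallback uses known chemistry, sets out from prenylmagnesium chloride 3 and returns at 9. Compound 3 is added to paraformaldehyde in THF, reacting at its γ-carbon to give 2,2-dimethylbut-3-en-1-ol F1. Swern oxidation gives 2,2-dimethylbut-3-enal F2. Horner–Wadsworth–Emmons olefination with diethyl [2-(morpholin-4-yl)-2-oxoethyl]phosphonate (LiCl, DBU, MeCN) gives (2E)-4,4-dimethyl-1-(morpholin-4-yl)hexa-2,5-dien-1-one F3. Copper-catalysed enantioselective conjugate borylation of this unsaturated amide (CuCl, NaOt-Bu, (S)-1-[(R)-2-(diphenylphosphino)ferrocenyl]ethyldicyclohexylphosphine or its antipode as required, B2pin2, MeOH, THF) should then place boron at C3 and give 9.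

Step 9. Approach of NBS to the back of the C–B bond is crowded by the neighbouring quaternary carbon, so the polar substitution may slow down and electron transfer to NBS may take over, which would erode the inversion at C3. The fallback sets out from 15 and returns at 17. Oxidation with NaBO3·4H2O in THF/H2O converts the C–B bond with retention into the alcohol (1R,5R)-5-{[tert-butyl(dimethyl)silyl]oxy}-4-iodo-2,2-dimethylcyclohex-3-en-1-ol F4. Tf2O and pyridine in CH2Cl2 at −20 °C give (1R,5R)-5-{[tert-butyl(dimethyl)silyl]oxy}-4-iodo-2,2-dimethylcyclohex-3-en-1-yl trifluoromethanesulfonate F5. Displacement with LiBr in a dipolar aprotic solvent then gives 17 by SN2 with inversion; this is expected to be slow at such a centre and to compete with elimination and rearrangement, but it involves no electron-transfer pathway.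

Step 12. The allylic alkoxyphosphonium ion may ionise, or the neighbouring chlorine may participate, which would cost the inversion at C7, move the double bond, or exchange the halogens between C7 and C8. The fallback sets out from 21 and returns at 22, and separates activation from displacement. MsCl and Et3N in CH2Cl2 at −20 °C give (1S)-1-[(4S,6R)-4-bromo-6-{[tert-butyl(dimethyl)silyl]oxy}-3,3-dimethylcyclohex-1-en-1-yl]-2-chloroethyl methanesulfonate F6. This covalent sulfonate is treated with LiBr in acetone at 0 °C, where free bromide should displace it by SN2 with inversion to give 22.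

**Further compounds**
F1 | step 3 | 2,2-dimethylbut-3-en-1-ol | C=CC(C)(C)CO
F2 | step 3 | 2,2-dimethylbut-3-enal | C=CC(C)(C)C=O
F3 | step 3 | (2E)-4,4-dimethyl-1-(morpholin-4-yl)hexa-2,5-dien-1-one | C=CC(C)(C)/C=C/C(=O)N1CCOCC1
F4 | step 9 | (1R,5R)-5-{[tert-butyl(dimethyl)silyl]oxy}-4-iodo-2,2-dimethylcyclohex-3-en-1-ol | CC(C)(C)[Si](C)(C)O[C@@H]1C[C@@H](O)C(C)(C)C=C1I
F5 | step 9 | (1R,5R)-5-{[tert-butyl(dimethyl)silyl]oxy}-4-iodo-2,2-dimethylcyclohex-3-en-1-yl trifluoromethanesulfonate | CC(C)(C)[Si](C)(C)O[C@@H]1C[C@@H](OS(=O)(=O)C(F)(F)F)C(C)(C)C=C1I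
F6 | step 12 | (1S)-1-[(4S,6R)-4-bromo-6-{[tert-butyl(dimethyl)silyl]oxy}-3,3-dimethylcyclohex-1-en-1-yl]-2-chloroethyl methanesulfonate | CC(C)(C)[Si](C)(C)O[C@@H]1C[C@H](Br)C(C)(C)C=C1[C@H](OS(C)(=O)=O)CCl
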